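Oak, birch and alder share one set of constants, G at 0.0200 M, J at 0.240 M and one temperature, and differ in the Z charged.

common to all: G 0.0200 M

| run | Z | J | E | time |
|---|---|---|---|---|
| oak | 0.200 M | 0.240 M |  |  |
| ash | 0.0800 M | 0.120 M |  |  |
| birch | 0.300 M | 0.240 M |  |  |
| larch | 0.200 M | 0.240 M | 0.100 M |  |
| alder | 0.490 M | 0.240 M |  | 6.5 min |

| run | time / min | [Z] / M |
|---|---|---|
| oak run | 0.49 | 0.1968 |
| oak run | 1.5 | 0.1684 |
| oak run | 2.9 | 0.1289 |
| oak run | 4.5 | 0.0939 |
| oak run | 6.5 | 0.0646 |
| ash run | 0.49 | 0.0789 |
| ash run | 1.5 | 0.0712 |
| ash run | 2.9 | 0.0574 |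
| ash run | 4.5 | 0.0377 |
| ash run | 6.5 | 0.0266 |
| birch run | 0.49 | 0.2941 |
| birch run | 1.5 | 0.2697 |
| birch run | 2.9 | 0.2280 |
| birch run | 4.5 | 0.1915 |
| birch run | 6.5 | 0.1611 |
| larch run | 0.49 | 0.1958 |
| larch run | 1.5 | 0.1703 |
| larch run | 2.9 | 0.1358 |
| larch run | 4.5 | 0.1054 |
| larch run | 6.5 | 0.0836 |

(each reading ± 0.001 M)

- Overall: Z + J -> E, with G as catalyst.
- Constant volume, constant temperature.
- A reading of a species includes what of it is bound.
- "The second partner" is J.
- An order is taken over about fifteen percent of the charge, up and down.

1. reaction order in [Z] at the outset, round the charge of the oak run, defined at two percent of the Z turned into E (one fixed amount of E, the same in the runs compared)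
2. reaction order in [J] at the outset, round the charge of the oak run, defined at two percent of the Z turned into E
3. Z in the alder run at 6.5 min, as a share of the Z charged

We begin with the end state. By the overall equation, each J takes one Z. In alder J is the limiting reagent (0.240 M against 0.490 M), so by that equation a complete reaction leaves 51.0% of the Z charged.

How far does alder get by 6.5 min? We call the Z gone by that time the take, T. Oak's take is 0.135 M and birch's is 0.139 M. The Z charge rose by a factor of 1.50, but the take rose by a factor of only 1.03.

What is that worth as a rule? We define the take exponent n as the power of the Z charge that the take follows at fixed J and G and at 6.5 min: n = 0.0629. This is a reading, and a rough one, since each reading scatters by 0.001 M.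

Carrying n beyond birch to alder, our take is 0.143 M. That leaves 70.8% of the Z charged, more than the 51.0% of the end state. We also commit to an order in Z near n.

The forecast gives 71% (range 69.8% to 74%), a little above ours. It calls the working rate “nearly zero order in Z and about first order in J”, but it lets the lag shorten with more Z. So at the outset it gives 0.42 in Z, against our n, and 0.6 in J.

    Jy + Z ⇌ GZ, settled at all times (99.30 /M)
    GZ + J → E + Jy + Q (9.180 /M/min)
    E + J → X (0.5850 /M/min)
    G + J → Jy + J (4.974 /M/min)

The flask gives 71.2% for alder, 0.034 for the order in Z and 1.0 for the order in J. Where two percent of oak's Z has turned, birch runs at 1.0 times oak's rate. Now we take n to the ash run, whose rate at that same amount of E is 0.0076 M/min against oak's 0.016 M/min, a ratio of 0.465. Ash's Z charge, 0.400 of oak's, is worth a factor of 0.944 through n. That leaves 0.493 for J, whose charge stands at 0.500 of oak's, so the order in J reads 1.02.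

The data stem from a simulated flask from invented constants.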